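A small charge of catalyst, 6.8 mol%, works fast: by 0.667 h target and side product in the south-west run together hold 12.5 times the catalyst charge, an average of 1.28 h⁻¹ in units of the starting material charged. The new flask is this same run followed further.

| flask | starting material | reagent | catalyst | remark | time |
|---|---|---|---|---|---|
| south-west | 0.40 M | 2.5 equiv | 6.8 mol% | the very flask that is asked about, followed so far |  |
| flask | 0.40 M | 2.50 equiv | 6.8 mol% |  | 6.0 h |

south-west run (percent of the starting material charged)

| time / h | target / % | side product / % |
|---|---|---|
| 0.667 | 63.9 | 21.2 |
| 1.33 | 58.5 | 32.6 |
| 2.00 | 55.6 | 34.2 |
| 2.50 | 53.3 | 41.6 |
| 3.00 | 50.6 | 45.1 |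

(each reading ± 1 percentage point)

- share of target in target plus side product at 2.5 min
- share of target in target plus side product at 6.0 h

- percent here means starting material units held: one side product counts as two
- on the list of suspects stand: reagent + catalyst + intermediate <-> catalyst + target; starting material + catalyst <-> catalyst + intermediate; starting material + target -> side product

After that steep start the target curve turns down. From 1.33 h to 3.00 h target loses 7.9 percentage points while side product gains 12 points, and the two reach 95.7% together. Counted in turnovers, each coupling takes one target and one starting material, and if that starting material has fallen back from target, the coupling costs two targets. If the reversible steps keep starting material in proportion to target at a steady reagent level, the loss goes as target squared (apparent second order), so the reciprocal of target, as a fraction of the charge, climbs straight with time. Between those readings it climbs 0.160 h⁻¹, the reciprocal clock, a reading with their scatter in it. Holding that sum, target crosses side product at 3.71 h. At 6.0 h this reckoning has target at 40.7% and a share of 42.6%.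

The forecast gives 96% (90% to 99.5%) at 2.5 min and 42% (36% to 48%) at 6.0 h, holding that “target returns to starting material, which then couples with target irreversibly”.

The flask gives 93.8% at 2.5 min and 40.8% at 6.0 h, with 38.5% target against the clock's 40.7%.

    reagent + catalyst + intermediate ⇌ catalyst + target (K = 13.0 M⁻¹, k = 0.127 M⁻² s⁻¹)
    starting material + catalyst ⇌ catalyst + intermediate (K = 2.07, k = 0.0753 M⁻¹ s⁻¹)
    starting material + target → side product (k = 0.00188 M⁻¹ s⁻¹)

With the falling back of target to reagent and intermediate struck out, the share at 6.0 h stands at 75.1%. The neighbour flask with 6.20 equiv of reagent holds 2.96 times this flask's reagent at 6.0 h. If the reversible steps stand near balance, starting material per target goes as one over reagent, so the clock is divided by that ratio; started from this flask's line carried back to time zero, it gives 54.9% target at 6.0 h, and that neighbour holds 56.7%.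

The numbers in the tables come from a simulation for an exercise; the scatter is artificial.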